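**Retrosynthetic overview**
- The free C15 alcohol is released last by regioselective enzymatic deacetylation of a 6β,7α,15-triacetate, itself made from the triol.
- 6β-OH comes from a 7α-OH-directed, α-face hydride reduction of a C6 ketone; 7α-OH and the C8=C9 olefin come from deconjugative α-hydroxylation of the extended dienolate of a labd-7-en-6-one.
- The enone comes from allylic oxidation at C6 of a labda-7,13E-dien-15-yl acetate.
- Rings A and B are formed together in one enantioselective proton-initiated bicyclization of an acyclic all-E C20 tetraenyl acetate: C4–C5 (ring A) first, then C9–C10 (ring B), then loss of H7; this also sets C5, C9 and C10.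
- The tetraenyl acetate is the acetate of the commercial all-E C20 alcohol; no ring is formed after the key step.

Assumption: the (R)-diol·SbCl5 acid is taken to give the 5S,10S (normal labdane) series, and the (S)-diol is used if the sense of induction is the opposite; α/β follow labdane numbering (β = face of the C10 methyl).

**Route**

Step 1
Reactants: 1 (2E,6E,10E)-geranylgeraniol
Product: 2 (2E,6E,10E)-geranylgeranyl acetate
Conditions: Ac2O, pyridine, DMAP (cat.), CH2Cl2, 0 °C to rt
Reagents that add atoms: acetic anhydride, CC(=O)OC(C)=O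
Why: DMAP-catalysed O-acetylation of the primary allylic alcohol; the ester survives the acid and chromium steps and inductively deactivates the neighbouring olefin; no stereocentre is formed.

Step 2
Reactants: 2 (2E,6E,10E)-geranylgeranyl acetate
Product: 4 labda-7,13E-dien-15-yl acetate (5α-H/9α-H/10β-CH3), via 15-acetoxylabd-13E-en-8-yl cation 3 (not isolated)
Conditions: (R)-3,3′-dichloro-1,1′-bi-2-naphthol·SbCl5 (1:1, 0.5 equiv), CH2Cl2, −78 °C
Reagents that add atoms: none
Why: Proposed new method: the chiral Brønsted acid (diol O–H acidified by SbCl5) protonates C3 of the terminal isopropylidene olefin on one face while the two E-olefins fold in an all-chair, antiperiplanar (Stork–Eschenmoser) array, so the C4–C5 bond (ring A) and the C9–C10 bond (ring B) form in one cationic cascade that fixes 5α-H, 10β-CH3 and 9α-H together; the tertiary C8 cation 3 then loses the axial 7α-H to the bulky counter-anion faster than the acetate-deactivated side-chain olefin can add, giving the C7 olefin (any C8(17) or C8(9) isomer is removed on AgNO3-silica); the closest known reactions are the SbCl5·dichlorobinaphthol proton-initiated polycyclization of aryl-terminated polyenes and the superacid cyclization of farnesyl acetate to drimenyl acetate.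

Step 3
Reactants: 4 labda-7,13E-dien-15-yl acetate
Product: 5 6-oxolabda-7,13E-dien-15-yl acetate (5α-H/9α-H/10β-CH3)
Conditions: CrO3, 3,5-dimethylpyrazole, CH2Cl2, −20 °C
Reagents that add atoms: chromium trioxide, O=[Cr](=O)=O
Why: Allylic oxidation with the CrO3·3,5-dimethylpyrazole complex attacks the more electron-rich ring olefin (the side-chain olefin is deactivated by its allylic acetate) and turns the C6 methylene into the conjugated enone; C5 keeps 5α-H, which is also the thermodynamic configuration next to the new ketone.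

Step 4
Reactants: 5 6-oxolabda-7,13E-dien-15-yl acetate
Product: 7 7α,15-dihydroxylabda-8,13E-dien-6-one (5α-H/10β-CH3), via dipotassium 6,8-dienolate 15-alkoxide 6 (not isolated)
Conditions: t-BuOK (2.5 equiv), THF, 0 °C; then trans-2-(phenylsulfonyl)-3-phenyloxaziridine, −78 °C; AcOH
Reagents that add atoms: trans-2-(phenylsulfonyl)-3-phenyloxaziridine, O=S(=O)(c1ccccc1)N1OC1c1ccccc1
Why: Under equilibrating conditions t-BuOK cleaves the acetate and removes the axial γ-proton at C9 to give the more substituted endocyclic dienolate 6 (deconjugative enolisation); Davis α-hydroxylation then delivers oxygen to the α-carbon C7 (the γ-carbon C9 is tertiary and neopentylic) from the α-face, anti to the C10 methyl, which sets 7α-OH and leaves the olefin at C8=C9.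

Step 5
Reactants: 7 7α,15-dihydroxylabda-8,13E-dien-6-one
Product: 8 labda-8,13E-diene-6β,7α,15-triol
Conditions: Me4NBH(OAc)3, MeCN/AcOH, −30 °C
Reagents that add atoms: none
Why: Hydroxyl-directed (Evans–Saksena type) reduction: the boron bound to the 7α-oxygen delivers hydride internally to the α-face of C6, the face also favoured sterically because the β-face is screened by the axial 4β- and 10β-methyl groups, so the 6β-alcohol trans to 7α-OH results; the mildly acidic medium avoids base-induced ketol isomerisation.

Step 6
Reactants: 8 labda-8,13E-diene-6β,7α,15-triol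
Product: 9 6β,7α,15-triacetoxylabda-8,13E-diene
Conditions: Ac2O, DMAP, pyridine, 50 °C
Reagents that add atoms: acetic anhydride, CC(=O)OC(C)=O
Why: Exhaustive DMAP-catalysed acetylation (the hindered axial 6β-OH needs warming); the trans-diaxial diol cannot undergo acyl migration and no stereocentre is touched.

Step 7
Reactants: 9 6β,7α,15-triacetoxylabda-8,13E-diene
Product: 10 (5S,6S,7S,10S)-6β,7α-diacetoxylabda-8,13E-dien-15-ol (CNP0187815.1)
Conditions: Candida antarctica lipase B (immobilised), n-BuOH, MTBE, 30 °C
Reagents that add atoms: none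
Why: Lipase-catalysed transesterification removes only the unhindered primary allylic acetate; the two ring acetates (6β axial and 1,3-diaxial to two methyl groups, 7α next to it) do not fit the active site, so the 6,7-diacetate with free C15–OH is obtained.

**Compound list**
1 | (2E,6E,10E)-geranylgeraniol | CC(C)=CCC/C(C)=C/CC/C(C)=C/CC/C(C)=C/CO | starting material
2 | (2E,6E,10E)-geranylgeranyl acetate | CC(C)=CCC/C(C)=C/CC/C(C)=C/CC/C(C)=C/COC(C)=O | intermediate
3 | 15-acetoxylabd-13E-en-8-yl cation (5α-H, 9α-H, 10β-CH3) | C1C[C+](C)[C@H](CC/C(C)=C/COC(C)=O)[C@@]2(C)CCCC(C)(C)[C@H]12 | intermediate (not isolated)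
4 | labda-7,13E-dien-15-yl acetate (5α-H, 9α-H, 10β-CH3) | C1C=C(C)[C@H](CC/C(C)=C/COC(C)=O)[C@@]2(C)CCCC(C)(C)[C@H]12 | intermediate
5 | 6-oxolabda-7,13E-dien-15-yl acetate (5α-H, 9α-H, 10β-CH3) | O=C1C=C(C)[C@H](CC/C(C)=C/COC(C)=O)[C@@]2(C)CCCC(C)(C)[C@H]12 | intermediate
6 | dipotassium labda-6,8,13E-triene-6,15-diolate (5α-H, 10β-CH3) | [K+].[K+].[O-]C1=CC(C)=C(CC/C(C)=C/C[O-])[C@@]2(C)CCCC(C)(C)[C@H]12 | intermediate (not isolated)
7 | 7α,15-dihydroxylabda-8,13E-dien-6-one (5α-H, 10β-CH3) | O=C1[C@@H](O)C(C)=C(CC/C(C)=C/CO)[C@@]2(C)CCCC(C)(C)[C@H]12 | intermediate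
8 | labda-8,13E-diene-6β,7α,15-triol | O[C@@H]1[C@@H](O)C(C)=C(CC/C(C)=C/CO)[C@@]2(C)CCCC(C)(C)[C@H]12 | intermediate
9 | 6β,7α,15-triacetoxylabda-8,13E-diene | CC(=O)O[C@@H]1[C@@H](OC(C)=O)C(C)=C(CC/C(C)=C/COC(C)=O)[C@@]2(C)CCCC(C)(C)[C@H]12 | intermediate
10 | (5S,6S,7S,10S)-6β,7α-diacetoxylabda-8,13E-dien-15-ol | CC(=O)O[C@@H]1[C@@H](OC(C)=O)C(C)=C(CC/C(C)=C/CO)[C@@]2(C)CCCC(C)(C)[C@H]12 | target

**Step count and risks**
Total steps: 7. Longest linear sequence: 7 steps (1 to 10).

Steps most likely to fail: 2, 3 and 4.

Step 2 (stopping at the bicycle, olefin position and enantioselectivity all depend on one acid). The fallback sets out from 2 and comes back at 4. An iodonium ion starts the cascade instead of a chiral proton: N-iodosuccinimide with a stoichiometric chiral binaphthol-derived phosphoramidite promoter (toluene, −40 °C) transfers the iodonium ion to the terminal olefin. The same chair–chair bicyclization then gives 3β-iodolabda-7,13E-dien-15-yl acetate F1, with the iodide equatorial at the initiation site. Radical deiodination (Bu3SnH, AIBN, benzene, 80 °C) gives 4.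

Step 3 (competition from the side-chain olefin, over-oxidation). The fallback sets out from 4 and comes back at 7. Methanolysis (K2CO3, MeOH) gives labda-7,13E-dien-15-ol F2. With excess CrO3·3,5-dimethylpyrazole the allylic alcohol is oxidised first, and the enal conjugation then switches off the side-chain olefin while C6 is oxidised, giving 6-oxolabda-7,13E-dien-15-al F3. NaBH(OAc)3 (benzene, rt) reduces only the aldehyde to 15-hydroxylabda-7,13E-dien-6-one F4. Under the step 4 conditions F4 forms dienolate 6 directly and gives 7.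

Step 4 (α- versus γ-attack, endo- versus exocyclic dienolate, base-sensitive ketol). The fallback sets out from 5 and comes back at 9. Soft enolisation (TBSOTf, Et3N, CH2Cl2, 0 °C to rt) gives 6-(tert-butyldimethylsilyloxy)labda-6,8,13E-trien-15-yl acetate F5. OsO4 (cat.) with N-methylmorpholine N-oxide dihydroxylates the electron-rich, less hindered C6=C7 enol ether bond from the α-face, and the silyl hemiketal collapses under neutral conditions to 7α-hydroxy-6-oxolabda-8,13E-dien-15-yl acetate F6. Reduction as in step 5 gives 6β,7α-dihydroxylabda-8,13E-dien-15-yl acetate F7, and acetylation as in step 6 gives 9.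

**Further compounds**
F1 | step 2 | 3β-iodolabda-7,13E-dien-15-yl acetate | C1C=C(C)[C@H](CC/C(C)=C/COC(C)=O)[C@@]2(C)CC[C@H](I)C(C)(C)[C@H]12
F2 | step 3 | labda-7,13E-dien-15-ol | C1C=C(C)[C@H](CC/C(C)=C/CO)[C@@]2(C)CCCC(C)(C)[C@H]12
F3 | step 3 | 6-oxolabda-7,13E-dien-15-al | O=C1C=C(C)[C@H](CC/C(C)=C/C=O)[C@@]2(C)CCCC(C)(C)[C@H]12
F4 | step 3 | 15-hydroxylabda-7,13E-dien-6-one | O=C1C=C(C)[C@H](CC/C(C)=C/CO)[C@@]2(C)CCCC(C)(C)[C@H]12
F5 | step 4 | 6-(tert-butyldimethylsilyloxy)labda-6,8,13E-trien-15-yl acetate | CC(C)(C)[Si](C)(C)OC1=CC(C)=C(CC/C(C)=C/COC(C)=O)[C@@]2(C)CCCC(C)(C)[C@H]12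
F6 | step 4 | 7α-hydroxy-6-oxolabda-8,13E-dien-15-yl acetate | O=C1[C@@H](O)C(C)=C(CC/C(C)=C/COC(C)=O)[C@@]2(C)CCCC(C)(C)[C@H]12
F7 | step 4 | 6β,7α-dihydroxylabda-8,13E-dien-15-yl acetate | O[C@@H]1[C@@H](O)C(C)=C(CC/C(C)=C/COC(C)=O)[C@@]2(C)CCCC(C)(C)[C@H]12
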